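**Plan**

- Target: (S)-5-hydroxy-5-nonadecylcyclohex-2-en-1-one, ring numbered C1 (C=O), C2=C3, C4H2, C5 (carbinol), C6H2.
- Retrosynthesis: after removal of an O-silyl group the ring is cut at C1–C2 and C3–C4, so that C2 and C3 leave as acetylene. What remains (C1, C6, C5, C4) is a 3-silyloxy-3-nonadecylcyclobutanone with a mirror plane through C1 and C5; C5 is therefore prochiral and the two C1–CH2 bonds are enantiotopic, which is the feature that lets one event expand the ring and create the stereocentre.
- The cyclobutanone is cut into dichloroketene (C1 and one CH2) and the silyl enol ether of henicosan-2-one (C5 and the other CH2); the ketone comes from icosanoic acid and methyllithium.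
- Forward: the C21 chain is made first, the four-membered ring follows by [2+2] cycloaddition and dechlorination, the six-membered ring (the only ring of the target) arises by two-carbon ring expansion with acetylene, and desilylation ends the route.
- Stereochemistry: the single stereocentre C5 comes from catalyst-controlled choice between the two enantiotopic C1–CH2 bonds by a chiral ligand on nickel; no bond at C5 is made or broken then or later.

Key step: step 5

Assumption: the sense of induction of the nickel–ligand pair cannot be predicted for this substrate class, so the ligand antipode that delivers S at C5 would be chosen after a screen; both antipodes are available.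

**Route**

Step 1
Reactants: 1 icosanoic acid; 2 methyllithium
Product: 5 henicosan-2-one, via lithium icosanoate 3 (not isolated), via dilithium henicosane-2,2-diolate 4 (not isolated)
Conditions: MeLi (2.2 equiv), THF, 0 °C to rt; inverse quench into cold 1 M aq. HCl
Reagents that add atoms: methyllithium, [Li]C
Why: Two equivalents of an organolithium convert a carboxylic acid into a methyl ketone (classical acid-to-ketone synthesis) because the dilithium gem-diolate is stable in the flask and releases the ketone only in the inverse acidic quench, after the excess MeLi has been destroyed.

Step 2
Reactants: 5 henicosan-2-one; 6 tert-butyldimethylsilyl chloride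
Product: 8 tert-butyl(henicos-1-en-2-yloxy)dimethylsilane, via lithium henicos-1-en-2-olate 7 (not isolated)
Conditions: LiN(i-Pr)2 (commercial solution, 1.1 equiv), THF, −78 °C; then TBSCl, DMPU, −78 °C to rt
Reagents that add atoms: tert-butyldimethylsilyl chloride, CC(C)(C)[Si](C)(C)Cl
Why: Kinetic enolization with a hindered lithium amide at −78 °C takes a proton from the less substituted methyl side, and O-silylation of the lithium enolate, accelerated by DMPU, fixes this regiochemistry as the terminal silyl enol ether (kinetic enolate trapping).

Step 3
Reactants: 8 tert-butyl(henicos-1-en-2-yloxy)dimethylsilane; 9 trichloroacetyl chloride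
Product: 11 (±)-3-[(tert-butyldimethylsilyl)oxy]-2,2-dichloro-3-nonadecylcyclobutan-1-one, via dichloroketene 10 (not isolated)
Conditions: Cl3CCOCl (slow addition), Zn–Cu couple, Et2O/DME, rt
Reagents that add atoms: trichloroacetyl chloride, ClC(Cl)(Cl)C(Cl)=O
Why: The thermal [2+2] ketene–alkene cycloaddition of dichloroketene, generated by zinc dehalogenation of the acid chloride, is fast and regioselective with electron-rich 2-silyloxyalkenes, the nucleophilic CH2 terminus bonding to the ketene carbonyl carbon so that the silyloxy carbon becomes C3 of the cyclobutanone; the one stereocentre formed is racemic and loses its stereogenicity in step 4.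

Step 4
Reactants: 11 (±)-3-[(tert-butyldimethylsilyl)oxy]-2,2-dichloro-3-nonadecylcyclobutan-1-one
Product: 12 3-[(tert-butyldimethylsilyl)oxy]-3-nonadecylcyclobutan-1-one
Conditions: Zn dust, NH4Cl, MeOH/THF, 0 °C to rt
Reagents that add atoms: none
Why: Zinc-mediated reductive dechlorination of α,α-dichlorocyclobutanones in a buffered protic medium is the standard sequel to a dichloroketene cycloaddition, the zinc enolate being protonated faster than it can expel the poor silanolate leaving group, and with both chlorines gone the two ring CH2 groups are equivalent, so the product is achiral with a prochiral C3.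

Step 5
Reactants: 12 3-[(tert-butyldimethylsilyl)oxy]-3-nonadecylcyclobutan-1-one; 13 acetylene
Product: 14 (S)-5-[(tert-butyldimethylsilyl)oxy]-5-nonadecylcyclohex-2-en-1-one
Conditions: Ni(cod)2 (10 mol %), single-stereoisomer O,O'-(1,1'-binaphthalene-2,2'-diyl) N,N-bis(1-phenylethyl)phosphoramidite (20 mol %), toluene, 60–80 °C, C2H2 fed slowly as a dilute THF solution (syringe pump)
Reagents that add atoms: acetylene, C#C
Why: Proposed new method: zerovalent nickel should couple the carbonyl of 12 with acetylene by oxidative cyclization to a spirocyclic oxanickelacyclopentene of divalent nickel (C1–C2 formed), strain-driven β-carbon elimination then cleaves one C1–CH2 bond to give a seven-membered nickelacycle, and C(sp2)–C(sp3) reductive elimination forms C3–C4 and returns zerovalent nickel. The closest known reaction type is the Ni(cod)2–trialkylphosphine-catalysed insertion of internal alkynes into 3,3-disubstituted cyclobutanones to give cyclohex-2-enones, together with enantioselective nickel-catalysed desymmetrizations of 3-substituted cyclobutanones by tethered alkenes; neither acetylene itself nor an intermolecular enantioselective version has precedent. The six-membered ring closes by two-carbon ring expansion of the four-membered ring, a formal [4+2] union of C1–C6–C5–C4 with C2–C3 completed by the reductive elimination, which also fixes the alkene as cis and conjugated to C1. C5 becomes a stereocentre without any bond to it being made or broken, its configuration being set under catalyst control by the chiral phosphoramidite on nickel, which selects one of the two enantiotopic C1–CH2 bonds. The step needs this enantiotopic-bond selectivity, secured by the large difference between the bulky silyloxy group and the unbranched chain on C5, and chemoselectivity for cross-coupling over oligomerization of acetylene, secured by keeping the alkyne at low stationary concentration. The fully substituted C5 offers no hydrogen for β-hydride elimination from the nickelacycle, and the bulky silyl ether is a poor leaving group, which should hold back β-oxygen elimination.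

Step 6
Reactants: 14 (S)-5-[(tert-butyldimethylsilyl)oxy]-5-nonadecylcyclohex-2-en-1-one
Product: 15 (S)-5-hydroxy-5-nonadecylcyclohex-2-en-1-one
Conditions: HF·pyridine, excess pyridine, THF, 0 °C to rt (polypropylene vessel)
Reagents that add atoms: none
Why: Fluoride-mediated desilylation with pyridine-buffered HF cleaves only the O–Si bond under weakly acidic, non-enolizing conditions, so the tertiary alcohol should be freed with its configuration intact and without the base-induced β-elimination that would lead on to aromatization.

**Compound list**

1 | icosanoic acid | CCCCCCCCCCCCCCCCCCCC(O)=O | starting material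
2 | methyllithium | [Li]C | starting material
3 | lithium icosanoate | CCCCCCCCCCCCCCCCCCCC(=O)[O-].[Li+] | intermediate (not isolated)
4 | dilithium henicosane-2,2-diolate | CCCCCCCCCCCCCCCCCCCC(C)([O-])[O-].[Li+].[Li+] | intermediate (not isolated)
5 | henicosan-2-one | CCCCCCCCCCCCCCCCCCCC(C)=O | intermediate
6 | tert-butyldimethylsilyl chloride | CC(C)(C)[Si](C)(C)Cl | starting material
7 | lithium henicos-1-en-2-olate | CCCCCCCCCCCCCCCCCCCC(=C)[O-].[Li+] | intermediate (not isolated)
8 | tert-butyl(henicos-1-en-2-yloxy)dimethylsilane | CCCCCCCCCCCCCCCCCCCC(=C)O[Si](C)(C)C(C)(C)C | intermediate
9 | trichloroacetyl chloride | ClC(Cl)(Cl)C(Cl)=O | starting material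
10 | dichloroketene | ClC(Cl)=C=O | intermediate (not isolated)
11 | (±)-3-[(tert-butyldimethylsilyl)oxy]-2,2-dichloro-3-nonadecylcyclobutan-1-one (racemic) | CCCCCCCCCCCCCCCCCCCC1(O[Si](C)(C)C(C)(C)C)CC(=O)C1(Cl)Cl | intermediate
12 | 3-[(tert-butyldimethylsilyl)oxy]-3-nonadecylcyclobutan-1-one (achiral) | CCCCCCCCCCCCCCCCCCCC1(O[Si](C)(C)C(C)(C)C)CC(=O)C1 | intermediate
13 | acetylene | C#C | starting material
14 | (S)-5-[(tert-butyldimethylsilyl)oxy]-5-nonadecylcyclohex-2-en-1-one | CCCCCCCCCCCCCCCCCCC[C@]1(O[Si](C)(C)C(C)(C)C)CC=CC(=O)C1 | intermediate
15 | (S)-5-hydroxy-5-nonadecylcyclohex-2-en-1-one | CCCCCCCCCCCCCCCCCCC[C@]1(O)CC=CC(=O)C1 | target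

**Step count and risks**

Total steps: 6. Longest linear sequence: 6 steps (1 → 5 → 8 → 11 → 12 → 14 → 15).

Steps most likely to fail:

Step 5. Nickel-mediated cyclotrimerization and polymerization of acetylene may consume the alkyne and the catalyst before the ketone is engaged. The ligand may also discriminate poorly between the two enantiotopic ring bonds, and the product enone may be drawn into further cocyclization with acetylene. The fallback uses known reaction types only, sets out from henicosan-2-one 5 and comes back to the route at the target 15, replacing the desymmetrization by a stereochemical relay.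
- Enolization of 5 on the methyl side with the appropriate antipode of diisopinocampheylboron chloride (Ipc2BCl) and Et3N, then addition to acrolein at −78 °C with oxidative work-up (reagent-controlled boron aldol reaction), should give (R)-3-hydroxytetracos-1-en-5-one F1.
- Addition of allylmagnesium bromide to the magnesium alkoxide chelate of F1 (THF, −78 °C, chelation-controlled 1,2-addition) is expected to give mainly (3R,5S)-5-nonadecylocta-1,7-diene-3,5-diol F2.
- Only the configuration at C5 matters, because the C3 carbinol is oxidized away at the end. The minor diastereomer would be removed by chromatography here or after ring closure, and if the induction ran the other way the other antipode of the boron reagent would be used.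
- Ring-closing metathesis of F2 with the second-generation Grubbs catalyst (CH2Cl2, 40 °C) should close C2=C3 with loss of ethylene and give (1R,5S)-5-nonadecylcyclohex-2-ene-1,5-diol F3.
- MnO2 in CH2Cl2 should oxidize only the allylic secondary alcohol of F3 and give 15.

Step 4. The zinc enolate formed after the first chlorine is lost may expel silanolate, or methanol may attack the electron-poor carbonyl and open the strained ring in a haloform-type cleavage. The fallback sets out from 11 and comes back at 12 by a homolytic chain reduction in place of the two-electron metal reduction: tris(trimethylsilyl)silane (2.5 equiv) and AIBN in toluene at 80 °C should remove both chlorines through α-keto radicals. No enolate and no protic nucleophile are present, so neither elimination nor ring opening has a pathway.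

Step 6. Dehydration across C5–C6 followed by tautomerization to the aromatic ring may compete, or the hindered tertiary silyl ether may cleave so slowly that forcing conditions become necessary. The fallback sets out from 14 and comes back at 15 by taking the carbonyl out of play during deprotection.
- Luche reduction (NaBH4, CeCl3·7H2O, MeOH/THF, −78 °C) should give (5S)-5-[(tert-butyldimethylsilyl)oxy]-5-nonadecylcyclohex-2-en-1-ol F4 as a mixture of C1 epimers.
- TBAF in THF (rt to 50 °C), harmless now that nothing can enolize, should give (5S)-5-nonadecylcyclohex-2-ene-1,5-diol F5 as the same epimer mixture.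
- MnO2 in CH2Cl2 should reoxidize the allylic alcohol of both epimers to 15.

**Further compounds**

F1 | step 5 | (R)-3-hydroxytetracos-1-en-5-one | C=C[C@H](O)CC(=O)CCCCCCCCCCCCCCCCCCC
F2 | step 5 | (3R,5S)-5-nonadecylocta-1,7-diene-3,5-diol | C=C[C@H](O)C[C@@](O)(CC=C)CCCCCCCCCCCCCCCCCCC
F3 | step 5 | (1R,5S)-5-nonadecylcyclohex-2-ene-1,5-diol | C1=CC[C@@](O)(CCCCCCCCCCCCCCCCCCC)C[C@H]1O
F0 | step 4 | none | none
F4 | step 6 | (5S)-5-[(tert-butyldimethylsilyl)oxy]-5-nonadecylcyclohex-2-en-1-ol, both C1 epimers | CCCCCCCCCCCCCCCCCCC[C@]1(O[Si](C)(C)C(C)(C)C)CC=CC(O)C1
F5 | step 6 | (5S)-5-nonadecylcyclohex-2-ene-1,5-diol, both C1 epimers | CCCCCCCCCCCCCCCCCCC[C@]1(O)CC=CC(O)C1
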